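**Strategy.** Everything rests on cutting the enol-ether bond O–C3 of the 3(2H)-furanone (O, C3, C2, C1, C10; germacrane numbering). This exposes a ten-membered germacranolide that holds a C1-keto C2≡C3 ynone, with the tertiary C10 hydroxyl lying across the ring from C3. A gold-catalysed transannular 5-endo-dig hydroalkoxylation stitches O10 to C3 and creates, in one operation, the furanone, its C2=C3 enol-ether double bond and the oxygen bridge of the bicyclic core. The precursor is a cyclodec-4-en-2-yn-1-one already carrying the trans-fused α-methylene lactone. It is made by a chromium-mediated Barbier macrocyclisation (C6–C7) of an acyclic bromo-enal built from a glutamic-acid-derived lactone, a Z-enyne acetal and methyl acrylate.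

Key step: step 20

Remark on the chemistry: atom positions are written in germacrane numbering (C1 ketone, C2=C3, C4=C5, C6/C7 lactone fusion, C8 ester carbinol, C9 methylene, C10 quaternary carbon, C11–C13 methylene lactone). Centres that are planarised later (C3 of 12, C1 in 18–27, C7 of 21) are carried as epimer mixtures.

**Step 1**
Reactants: 1 (Z)-3-methylpent-2-en-4-yn-1-ol
Product: 2 (Z)-3-methylpent-2-en-4-ynal
Conditions: MnO2 (activated, 15 equiv), CH2Cl2, 0 °C to rt
Reagents that add atoms: none
Why: Heterogeneous manganese dioxide oxidation of the allylic alcohol is neutral, so the Z alkene and the terminal alkyne should survive; the volatile enynal is carried on as a solution.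

**Step 2**
Reactants: 2 (Z)-3-methylpent-2-en-4-ynal
Product: 3 (Z)-5,5-dimethoxy-3-methylpent-3-en-1-yne
Conditions: HC(OMe)3, MeOH, pyridinium p-toluenesulfonate (cat.), rt
Reagents that add atoms: trimethyl orthoformate, COC(OC)OC
Why: Acid-catalysed acetalisation driven by the orthoformate masks the future C6 aldehyde so that the alkyne can be metallated, and the weak acid should not isomerise the Z alkene.

**Step 3**
Reactants: 4 acetaldehyde; 5 tert-butyl acrylate
Product: 6 tert-butyl 3-hydroxy-2-methylidenebutanoate (racemic)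
Conditions: DABCO (0.3 equiv), neat, rt, 5 d
Reagents that add atoms: none
Why: Morita–Baylis–Hillman reaction; the carbinol centre is erased in step 5, so no stereocontrol is needed.

**Step 4**
Reactants: 6 tert-butyl 3-hydroxy-2-methylidenebutanoate
Product: 7 tert-butyl 3-acetoxy-2-methylidenebutanoate (racemic)
Conditions: Ac2O, pyridine, DMAP (cat.), CH2Cl2, 0 °C to rt
Reagents that add atoms: acetic anhydride, CC(=O)OC(C)=O
Why: Standard O-acetylation of the secondary allylic alcohol.

**Step 5**
Reactants: 7 tert-butyl 3-acetoxy-2-methylidenebutanoate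
Product: 8 tert-butyl (E)-2-(acetoxymethyl)but-2-enoate
Conditions: DABCO (0.2 equiv), THF, reflux
Reagents that add atoms: none
Why: Amine-catalysed 1,3-transposition of the acetate (two consecutive SN2' displacements through an allylammonium ion) should give the more stable trisubstituted alkene with the methyl trans to the ester (E); any Z isomer is removed by chromatography.

**Step 6**
Reactants: 8 tert-butyl (E)-2-(acetoxymethyl)but-2-enoate
Product: 9 (E)-2-(acetoxymethyl)but-2-enoic acid
Conditions: CF3CO2H, CH2Cl2, 0 °C to rt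
Reagents that add atoms: none
Why: Acidolysis of the tert-butyl ester frees the acid without touching the primary acetate or the alkene geometry.

**Step 7**
Reactants: 10 (R)-5-(hydroxymethyl)dihydrofuran-2(3H)-one
Product: 11 (R)-5-[(triethylsilyloxy)methyl]dihydrofuran-2(3H)-one
Conditions: Et3SiCl, imidazole, CH2Cl2, 0 °C
Reagents that add atoms: chlorotriethylsilane, CC[Si](Cl)(CC)CC
Why: Silylation of the only hydroxyl; the chiral-pool carbinol carbon becomes C8 (R), and a primary triethylsilyl ether is chosen because it can later be oxidised directly to the aldehyde.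

**Step 8**
Reactants: 11 (R)-5-[(triethylsilyloxy)methyl]dihydrofuran-2(3H)-one
Product: 12 (3S,5R)-3-hydroxy-5-[(triethylsilyloxy)methyl]dihydrofuran-2(3H)-one
Conditions: KN(SiMe3)2, THF, −78 °C; 2-(phenylsulfonyl)-3-phenyloxaziridine, −78 °C; AcOH quench
Reagents that add atoms: 2-(phenylsulfonyl)-3-phenyloxaziridine, O=S(=O)(c1ccccc1)N1OC1c1ccccc1
Why: Oxaziridine hydroxylation of the lactone enolate should place the hydroxyl mainly trans to the C5 substituent, but the ratio is immaterial because this carbon is planarised again in step 10.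

**Step 9**
Reactants: 12 (3S,5R)-3-hydroxy-5-[(triethylsilyloxy)methyl]dihydrofuran-2(3H)-one
Product: 13 (3S,5R)-3-(triethylsilyloxy)-5-[(triethylsilyloxy)methyl]dihydrofuran-2(3H)-one
Conditions: Et3SiCl, imidazole, DMAP (cat.), DMF, rt
Reagents that add atoms: chlorotriethylsilane, CC[Si](Cl)(CC)CC
Why: O-silylation protects the α-hydroxyl so that the lactone can be enolised a second time.

**Step 10**
Reactants: 13 (3S,5R)-3-(triethylsilyloxy)-5-[(triethylsilyloxy)methyl]dihydrofuran-2(3H)-one
Product: 14 (3R,5R)-3-methyl-3-(triethylsilyloxy)-5-[(triethylsilyloxy)methyl]dihydrofuran-2(3H)-one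
Conditions: LiN(i-Pr)2, THF, −78 °C; MeI, DMPU, −78 to −40 °C
Reagents that add atoms: iodomethane, CI
Why: Alkylation of the α-silyloxy lactone enolate should occur on the face opposite the C5 silyloxymethyl group (1,3-induction in the five-membered enolate), placing methyl trans and the silyloxy group cis to it, which sets the quaternary C10 centre (R).

**Step 11**
Reactants: 14 (3R,5R)-3-methyl-3-(triethylsilyloxy)-5-[(triethylsilyloxy)methyl]dihydrofuran-2(3H)-one
Product: 15 (3R,5R)-3-methyl-3-(triethylsilyloxy)-5-[(triethylsilyloxy)methyl]oxolan-2-ol (anomer mixture)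
Conditions: i-Bu2AlH, CH2Cl2, −78 °C; Rochelle salt work-up
Reagents that add atoms: none
Why: At −78 °C the aluminium hemiacetal of the hindered lactone is stable, so the reduction should stop at the lactol (future C1 at the aldehyde level).

**Step 12**
Reactants: 15 (3R,5R)-3-methyl-3-(triethylsilyloxy)-5-[(triethylsilyloxy)methyl]oxolan-2-ol; 3 (Z)-5,5-dimethoxy-3-methylpent-3-en-1-yne
Product: 18 (2R,4R,5RS,8Z)-10,10-dimethoxy-4,8-dimethyl-1,2,4,5-tetrakis(triethylsilyloxy)dec-8-en-6-yne, via lithium acetylide 16 (not isolated), via dilithium dialkoxide 17 (not isolated)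
Conditions: 3 (3 equiv), n-BuLi, THF, −78 °C; add 15, −78 to 0 °C; then Et3SiCl, DMAP (cat.), 0 °C to rt
Reagents that add atoms: chlorotriethylsilane, CC[Si](Cl)(CC)CC
Why: The lactol equilibrates with its hydroxy aldehyde, which is trapped by 1,2-addition of the acetylide (C1–C2 bond), and both lithium alkoxides are silylated in the same flask; the C1 epimer mixture and any silyl shuffling between O1 and O10 are harmless because C1 becomes a ketone and all silyl groups are removed together later.

**Step 13**
Reactants: 18 (2R,4R,5RS,8Z)-10,10-dimethoxy-4,8-dimethyl-1,2,4,5-tetrakis(triethylsilyloxy)dec-8-en-6-yne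
Product: 19 (2R,4R,5RS,8Z)-10,10-dimethoxy-4,8-dimethyl-2,4,5-tris(triethylsilyloxy)dec-8-en-6-ynal
Conditions: (COCl)2, Me2SO, CH2Cl2, −78 to −40 °C; then Et3N, −78 to 0 °C
Reagents that add atoms: none
Why: Under Swern conditions a primary triethylsilyl ether is attacked by the chlorosulfonium reagent and oxidised directly to the aldehyde (C7), while the secondary and tertiary silyl ethers and the acetal should stay intact.

**Step 14**
Reactants: 19 (2R,4R,5RS,8Z)-10,10-dimethoxy-4,8-dimethyl-2,4,5-tris(triethylsilyloxy)dec-8-en-6-ynal; 20 methyl acrylate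
Product: 21 methyl (3RS,4R,6R,7RS,10Z)-3-hydroxy-12,12-dimethoxy-6,10-dimethyl-2-methylidene-4,6,7-tris(triethylsilyloxy)dodec-10-en-8-ynoate
Conditions: DABCO (1 equiv), 20 (neat, excess), rt
Reagents that add atoms: none
Why: Morita–Baylis–Hillman reaction of the inductively activated α-silyloxy aldehyde installs C11–C13; the new carbinol centre is erased in step 15 and the weak amine base should not epimerise C8.

**Step 15**
Reactants: 21 methyl (3RS,4R,6R,7RS,10Z)-3-hydroxy-12,12-dimethoxy-6,10-dimethyl-2-methylidene-4,6,7-tris(triethylsilyloxy)dodec-10-en-8-ynoate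
Product: 22 methyl (2Z,4R,6R,7RS,10Z)-2-(bromomethyl)-12,12-dimethoxy-6,10-dimethyl-4,6,7-tris(triethylsilyloxy)dodeca-2,10-dien-8-ynoate
Conditions: NBS, Me2S, CH2Cl2, 0 °C to rt
Reagents that add atoms: N-bromosuccinimide, O=C1CCC(=O)N1Br
Why: The preformed bromosulfonium reagent activates the allylic hydroxyl and bromide displaces it in SN2' fashion, which should give the thermodynamically preferred (Z)-2-(bromomethyl)alkenoate under neutral conditions.

**Step 16**
Reactants: 22 methyl (2Z,4R,6R,7RS,10Z)-2-(bromomethyl)-12,12-dimethoxy-6,10-dimethyl-4,6,7-tris(triethylsilyloxy)dodeca-2,10-dien-8-ynoate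
Product: 23 methyl (2Z,4R,6R,7RS,10Z)-2-(bromomethyl)-6,10-dimethyl-12-oxo-4,6,7-tris(triethylsilyloxy)dodeca-2,10-dien-8-ynoate
Conditions: oxalic acid (cat.), moist SiO2, CH2Cl2, rt
Reagents that add atoms: water, O
Why: The allylic dimethyl acetal ionises far more readily than the secondary silyl ethers cleave, so very mild acid should unmask the Z-enal (C6) in the presence of the allylic bromide.

**Step 17**
Reactants: 23 methyl (2Z,4R,6R,7RS,10Z)-2-(bromomethyl)-6,10-dimethyl-12-oxo-4,6,7-tris(triethylsilyloxy)dodeca-2,10-dien-8-ynoate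
Product: 26 (6S,7R,8R,10R)-1,8,10-tris(triethylsilyloxy)germacra-4Z,11(13)-dien-2-yn-12,6-olide (C1 epimers), via allylchromium dichloride 24 (not isolated), via chromium alkoxide 25 (not isolated)
Conditions: CrCl2 (8 equiv), DMF, rt, slow addition of 23 (final 2 mM)
Reagents that add atoms: none
Why: Divalent chromium turns the allylic bromide into an allylchromium species that adds through C7 to the tethered aldehyde in a chair-like six-membered transition state (intramolecular Nozaki–Hiyama/Barbier allylation closing the ten-membered ring), and the alkoxide lactonises onto the methyl ester; by analogy with macrocyclic allylations of this lactone class, C5 and C8 are expected to sit pseudo-equatorial (6,7-anti, trans-fused lactone) with the aldehyde approaching C7 while the C8 silyloxy group is inside and ring carbon C9 anti to the forming bond, which sets C6 (S) and C7 (R).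

**Step 18**
Reactants: 26 (6S,7R,8R,10R)-1,8,10-tris(triethylsilyloxy)germacra-4Z,11(13)-dien-2-yn-12,6-olide
Product: 27 (6S,7S,8R,10R)-1,8,10-trihydroxygermacra-4Z,11(13)-dien-2-yn-12,6-olide (C1 epimers)
Conditions: HF·pyridine, pyridine, THF, 0 °C to rt
Reagents that add atoms: none
Why: Buffered fluoride cleaves all three triethylsilyl ethers under mildly acidic conditions that the methylene lactone and the enyne should tolerate.

**Step 19**
Reactants: 27 (6S,7S,8R,10R)-1,8,10-trihydroxygermacra-4Z,11(13)-dien-2-yn-12,6-olide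
Product: 28 (6S,7S,8R,10R)-8,10-dihydroxy-1-oxogermacra-4Z,11(13)-dien-2-yn-12,6-olide
Conditions: MnO2 (activated, 20 equiv), CH2Cl2, rt
Reagents that add atoms: none
Why: Manganese dioxide oxidises only the propargylic C1 carbinol (both epimers converge), leaving the saturated C8 and tertiary C10 hydroxyls, and glycol cleavage should be slow by comparison; the hydroxy ynone is filtered and used directly.

**Step 20**
Reactants: 28 (6S,7S,8R,10R)-8,10-dihydroxy-1-oxogermacra-4Z,11(13)-dien-2-yn-12,6-olide
Product: 29 (6S,7S,8R,10R)-8-hydroxy-1-oxo-3,10-epoxygermacra-2,4Z,11(13)-trien-12,6-olide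
Conditions: Ph3PAuCl (5 mol%), AgOSO2CF3 (5 mol%), toluene, rt
Reagents that add atoms: none
Why: Cationic monovalent gold coordinates the bent C2≡C3 triple bond of the ynone, the tertiary C10 hydroxyl adds anti to gold at the β-carbon C3, and protodeauration of the C2 vinyl-gold releases the 3(2H)-furanone and the catalyst. The closest known reaction type is the gold-catalysed cycloisomerisation of 2-hydroxyalk-4-yn-3-ones to 3(2H)-furanones, here run across a ten-membered ring. The furanone ring (O, C3, C2, C1, C10) closes in the 5-endo-dig mode and is the last ring formed, turning the cyclodecenynone into the oxygen-bridged bicycle. No stereocentre is created; C10 keeps its configuration because only its O–H bond is broken, and C6, C7 and C8 are untouched. The step needs chemoselectivity for O10 over O8 and regioselectivity for C3 over C2: O8 could reach the alkyne only by a 7-endo or an anti-Michael 6-exo path, whereas O10 sits 1,4 to C3 of the carbonyl-polarised alkyne, and relief of the alkyne bending strain adds driving force. The Z-C4=C5 alkene and the methylene lactone should be inert to the soft π-acid.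

**Step 21**
Reactants: 29 (6S,7S,8R,10R)-8-hydroxy-1-oxo-3,10-epoxygermacra-2,4Z,11(13)-trien-12,6-olide; 9 (E)-2-(acetoxymethyl)but-2-enoic acid
Product: 31 (6S,7S,8R,10R)-8-[(E)-2-(acetoxymethyl)but-2-enoyloxy]-1-oxo-3,10-epoxygermacra-2,4Z,11(13)-trien-12,6-olide (CNP0176571.1), via mixed anhydride 30 (not isolated)
Conditions: 9, 2,4,6-trichlorobenzoyl chloride, Et3N, toluene, rt; then 29, DMAP, rt
Reagents that add atoms: none
Why: Yamaguchi esterification acylates the only free hydroxyl (C8) with retention at C8, and the E geometry of the acyl group should be preserved under these mild conditions.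

**Compound list**
1 | (Z)-3-methylpent-2-en-4-yn-1-ol | C#C/C(C)=C\CO | starting material
2 | (Z)-3-methylpent-2-en-4-ynal | C#C/C(C)=C\C=O | intermediate
3 | (Z)-5,5-dimethoxy-3-methylpent-3-en-1-yne | C#C/C(C)=C\C(OC)OC | intermediate
4 | acetaldehyde | CC=O | starting material
5 | tert-butyl acrylate | C=CC(=O)OC(C)(C)C | starting material
6 | tert-butyl 3-hydroxy-2-methylidenebutanoate (racemic) | CC(O)C(=C)C(=O)OC(C)(C)C | intermediate
7 | tert-butyl 3-acetoxy-2-methylidenebutanoate (racemic) | CC(OC(C)=O)C(=C)C(=O)OC(C)(C)C | intermediate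
8 | tert-butyl (E)-2-(acetoxymethyl)but-2-enoate | C/C=C(\COC(C)=O)C(=O)OC(C)(C)C | intermediate
9 | (E)-2-(acetoxymethyl)but-2-enoic acid | C/C=C(\COC(C)=O)C(=O)O | intermediate
10 | (R)-5-(hydroxymethyl)dihydrofuran-2(3H)-one | OC[C@H]1CCC(=O)O1 | starting material
11 | (R)-5-[(triethylsilyloxy)methyl]dihydrofuran-2(3H)-one | CC[Si](CC)(CC)OC[C@H]1CCC(=O)O1 | intermediate
12 | (3S,5R)-3-hydroxy-5-[(triethylsilyloxy)methyl]dihydrofuran-2(3H)-one | CC[Si](CC)(CC)OC[C@H]1C[C@H](O)C(=O)O1 | intermediate
13 | (3S,5R)-3-(triethylsilyloxy)-5-[(triethylsilyloxy)methyl]dihydrofuran-2(3H)-one | CC[Si](CC)(CC)OC[C@H]1C[C@H](O[Si](CC)(CC)CC)C(=O)O1 | intermediate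
14 | (3R,5R)-3-methyl-3-(triethylsilyloxy)-5-[(triethylsilyloxy)methyl]dihydrofuran-2(3H)-one | CC[Si](CC)(CC)OC[C@H]1C[C@@](C)(O[Si](CC)(CC)CC)C(=O)O1 | intermediate
15 | (3R,5R)-3-methyl-3-(triethylsilyloxy)-5-[(triethylsilyloxy)methyl]oxolan-2-ol (anomer mixture) | CC[Si](CC)(CC)OC[C@H]1C[C@@](C)(O[Si](CC)(CC)CC)C(O)O1 | intermediate
16 | lithium (Z)-5,5-dimethoxy-3-methylpent-3-en-1-yn-1-ide | [Li+].[C-]#C/C(C)=C\C(OC)OC | intermediate
17 | dilithium (2R,4R,5RS,8Z)-10,10-dimethoxy-4,8-dimethyl-1,4-bis(triethylsilyloxy)dec-8-en-6-yne-2,5-diolate | [Li+].[Li+].CC[Si](CC)(CC)OC[C@H]([O-])C[C@@](C)(O[Si](CC)(CC)CC)C([O-])C#C/C(C)=C\C(OC)OC | intermediate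
18 | (2R,4R,5RS,8Z)-10,10-dimethoxy-4,8-dimethyl-1,2,4,5-tetrakis(triethylsilyloxy)dec-8-en-6-yne | CC[Si](CC)(CC)OC[C@H](O[Si](CC)(CC)CC)C[C@@](C)(O[Si](CC)(CC)CC)C(O[Si](CC)(CC)CC)C#C/C(C)=C\C(OC)OC | intermediate
19 | (2R,4R,5RS,8Z)-10,10-dimethoxy-4,8-dimethyl-2,4,5-tris(triethylsilyloxy)dec-8-en-6-ynal | O=C[C@H](O[Si](CC)(CC)CC)C[C@@](C)(O[Si](CC)(CC)CC)C(O[Si](CC)(CC)CC)C#C/C(C)=C\C(OC)OC | intermediate
20 | methyl acrylate | C=CC(=O)OC | starting material
21 | methyl (3RS,4R,6R,7RS,10Z)-3-hydroxy-12,12-dimethoxy-6,10-dimethyl-2-methylidene-4,6,7-tris(triethylsilyloxy)dodec-10-en-8-ynoate | C=C(C(=O)OC)C(O)[C@H](O[Si](CC)(CC)CC)C[C@@](C)(O[Si](CC)(CC)CC)C(O[Si](CC)(CC)CC)C#C/C(C)=C\C(OC)OC | intermediate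
22 | methyl (2Z,4R,6R,7RS,10Z)-2-(bromomethyl)-12,12-dimethoxy-6,10-dimethyl-4,6,7-tris(triethylsilyloxy)dodeca-2,10-dien-8-ynoate | BrC/C(C(=O)OC)=C\[C@H](O[Si](CC)(CC)CC)C[C@@](C)(O[Si](CC)(CC)CC)C(O[Si](CC)(CC)CC)C#C/C(C)=C\C(OC)OC | intermediate
23 | methyl (2Z,4R,6R,7RS,10Z)-2-(bromomethyl)-6,10-dimethyl-12-oxo-4,6,7-tris(triethylsilyloxy)dodeca-2,10-dien-8-ynoate | BrC/C(C(=O)OC)=C\[C@H](O[Si](CC)(CC)CC)C[C@@](C)(O[Si](CC)(CC)CC)C(O[Si](CC)(CC)CC)C#C/C(C)=C\C=O | intermediate
24 | allylchromium dichloride formed from 23 at C13 (trivalent chromium) | Cl[Cr](Cl)C/C(C(=O)OC)=C\[C@H](O[Si](CC)(CC)CC)C[C@@](C)(O[Si](CC)(CC)CC)C(O[Si](CC)(CC)CC)C#C/C(C)=C\C=O | intermediate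
25 | dichlorochromium alkoxide of the ten-membered 6-hydroxy-7-[1-(methoxycarbonyl)ethenyl] carbocycle (6S,7S,8R,10R) | C=C(C(=O)OC)[C@@H]1[C@@H](O[Cr](Cl)Cl)/C=C(/C)C#CC(O[Si](CC)(CC)CC)[C@](C)(O[Si](CC)(CC)CC)C[C@H]1O[Si](CC)(CC)CC | intermediate
26 | (6S,7R,8R,10R)-1,8,10-tris(triethylsilyloxy)germacra-4Z,11(13)-dien-2-yn-12,6-olide (C1 epimers) | C=C1C(=O)O[C@H]2/C=C(/C)C#CC(O[Si](CC)(CC)CC)[C@@](C)(C[C@@H](O[Si](CC)(CC)CC)[C@H]12)O[Si](CC)(CC)CC | intermediate
27 | (6S,7S,8R,10R)-1,8,10-trihydroxygermacra-4Z,11(13)-dien-2-yn-12,6-olide (C1 epimers) | C=C1C(=O)O[C@H]2/C=C(/C)C#CC(O)[C@@](C)(C[C@@H](O)[C@H]12)O | intermediate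
28 | (6S,7S,8R,10R)-8,10-dihydroxy-1-oxogermacra-4Z,11(13)-dien-2-yn-12,6-olide | C=C1C(=O)O[C@H]2/C=C(/C)C#CC(=O)[C@@](C)(C[C@@H](O)[C@H]12)O | intermediate
29 | (6S,7S,8R,10R)-8-hydroxy-1-oxo-3,10-epoxygermacra-2,4Z,11(13)-trien-12,6-olide | C=C1C(=O)O[C@H]2/C=C(/C)C3=CC(=O)[C@@](C)(C[C@@H](O)[C@H]12)O3 | intermediate
30 | (E)-2-(acetoxymethyl)but-2-enoic 2,4,6-trichlorobenzoic anhydride | C/C=C(\COC(C)=O)C(=O)OC(=O)c1c(Cl)cc(Cl)cc1Cl | intermediate
31 | (6S,7S,8R,10R)-8-[(E)-2-(acetoxymethyl)but-2-enoyloxy]-1-oxo-3,10-epoxygermacra-2,4Z,11(13)-trien-12,6-olide (CNP0176571.1) | C=C1C(=O)O[C@H]2/C=C(/C)C3=CC(=O)[C@@](C)(C[C@@H](OC(=O)/C(=C/C)COC(C)=O)[C@H]12)O3 | target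

**Step count.** Total: 21 steps. Longest linear sequence: 15 steps (steps 7 to 21, from lactone 10); the enyne acetal (steps 1–2) and the side-chain acid (steps 3–6) are convergent branches.

**Steps most likely to fail**

Step 17 (macrocyclisation). Ring closure of the strained ten-membered enyne may be slow, so intermolecular allylation (oligomers) or protonation of the allylchromium can compete. Closure through the alternative chair, or on the other face of C7, would give a cis-fused or C7-epimeric lactone.

Step 20 (key transannular closure). The catalyst may be diverted by the free hydroxyls or the enyne, the C8 hydroxyl may tie up the ketone as a transannular hemiketal, or gold-promoted hydration of the ynone may compete. The fallback sets out from 28 and uses the classical amine route to 3(2H)-furanones. Excess Et2NH in EtOH adds to C3 of the ynone and, reversibly, to the methylene lactone, giving the bis-adduct (6S,7S,8R,10R)-3,13-bis(diethylamino)-8,10-dihydroxy-1-oxogermacra-2,4Z-dien-12,6-olide F1. Aqueous AcOH induces addition–elimination of O10 at C3, still a transannular closure of the last ring, to give the 13-(diethylamino)-11,13-dihydro derivative of 29, F2. Quaternisation with MeI gives the ammonium iodide F3, and NaHCO3-induced elimination restores the methylene lactone, rejoining the route at 29.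

Step 14 (Morita–Baylis–Hillman). Addition of the ammonium enolate to the hindered α-silyloxy aldehyde may be so slow that base-mediated epimerisation at C8 or silyl migration competes. The fallback sets out from 19 and avoids the amine. Hydroalumination of methyl propiolate with i-Bu2AlH and N-methylmorpholine N-oxide in THF at 0 °C gives methyl 2-(diisobutylalumanyl)prop-2-enoate F4. This vinylalane adds to the aldehyde at low temperature (vinylalumination) and delivers 21 directly.

**Further compounds**
F1 | step 20 | (6S,7S,8R,10R)-3,13-bis(diethylamino)-8,10-dihydroxy-1-oxogermacra-2,4Z-dien-12,6-olide (C11 epimers) | CCN(CC)CC1C(=O)O[C@H]2/C=C(/C)C(N(CC)CC)=CC(=O)[C@@](C)(C[C@@H](O)[C@H]12)O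
F2 | step 20 | (6S,7S,8R,10R)-13-(diethylamino)-8-hydroxy-1-oxo-3,10-epoxygermacra-2,4Z-dien-12,6-olide (C11 epimers) | CCN(CC)CC1C(=O)O[C@H]2/C=C(/C)C3=CC(=O)[C@@](C)(C[C@@H](O)[C@H]12)O3
F3 | step 20 | N-methyl ammonium iodide of F2 | CC[N+](C)(CC)CC1C(=O)O[C@H]2/C=C(/C)C3=CC(=O)[C@@](C)(C[C@@H](O)[C@H]12)O3.[I-]
F4 | step 14 | methyl 2-(diisobutylalumanyl)prop-2-enoate | C=C(C(=O)OC)[Al](CC(C)C)CC(C)C
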